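Follow time in a closed, stirred flask of electrophile, free base and protonated nucleophile with a trace of protic impurity, and ask how much target stands after 2.0 h.

common to all: electrophile 14 mM; free base 16.8 mM; protonated nucleophile 14.7 mM

|  | protic impurity | remark | time |
|---|---|---|---|
| autumn | 0.19 mM | run made earlier |  |
| noon | 0.23 mM | run made earlier |  |
| zeta | 0.120 mM |  | 2.0 h |
| delta | 0.200 mM |  | 2.0 h |
| beta | 0.300 mM |  | 2.0 h |

| run | time / min | target / % | electrophile / % |
|---|---|---|---|
| autumn | 15.0 | 3.4 | 96.8 |
| autumn | 30.0 | 5.6 | 93.8 |
| autumn | 50.0 | 7.2 | 89.9 |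
| autumn | 60.0 | 8.6 | 88.5 |
| autumn | 80.0 | 9.4 | 85.6 |
| noon | 6.00 | 1.7 | 97.7 |
| noon | 12.0 | 2.4 | 97.2 |
| noon | 25.0 | 4.6 | 94.4 |
| noon | 40.0 | 6.5 | 91.9 |
| noon | 80.0 | 10.0 | 86.7 |

(standard deviation of a reading: 0.5 percentage points)

- "hardly changes" means that all values lie within two and a half points (for a concentration: within two and a half percent of the largest)

- amount of target at the end, in percent of the electrophile charged for zeta, delta, beta, in this order
- how the row runs (rises all the way / falls all the way / hardly changes / falls, then rises / rises, then falls)

Keep the books on the electrophile, the limiting reagent of the coupling, charged at 14 mM, less than the protonated nucleophile at 14.7 mM. Close them at 80.0 min, autumn first, then noon: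

Left as electrophile: 85.6%, 86.7%
Booked as target: 9.4%, 10.0%
Gap: 5 percentage points, 3.3 points

Each reading scatters by 0.5 points, and at 15.0 min the autumn gap is −0.2 points, so the autumn gap does not show yet at that first reading.

Now take the target entry. In the autumn run, time grows 4.00 times from 15.0 min to 60.0 min, yet target grows 2.53 times, with 88.5% of the electrophile still there. Assume, as my own reckoning, a brake that grows with the target. Let P be target and h the impurity, both as fractions of the electrophile charged:

dP/dt = c/(P + h), so P·P/2 + hP = ct

This is the parabolic growth law. The readings at 80.0 min give 0.00427 h⁻¹ for autumn and 0.00498 h⁻¹ for noon. Take the mean, 0.00463 h⁻¹, as the parabolic constant c: what P·P/2 + hP gains per hour, as read off these two scattered readings. Then solve for P at 2.0 h: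

P = √(h·h + 2ct) − h

zeta: h = 0.857%, P = 12.8%
delta: h = 1.43%, P = 12.2%
beta: h = 2.14%, P = 11.6%

The spread of my reckoned row is 1.2 points, so my row hardly changes. The law has no entry for the gap, so take these values as the high side.

The forecast, “Trimming slightly for reactant loss”, gives 12.1%, 11.6% and 11%, lower than my row, and the same shape: hardly changes.

The flasks give 11.5%, 11.4% and 11.2%: hardly changes.

    electrophile + acid set free → side product A (k = 1.00 M⁻¹ min⁻¹)
    electrophile + nucleophile → acid set free + target (k = 1.20 M⁻¹ min⁻¹)
    acid set free + free base ⇌ salt of the base, settled at all times (K = 16000 M⁻¹)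
    nucleophile + protic impurity → quenched reagent (k = 97.0 M⁻¹ min⁻¹)
    electrophile + target → side product B (k = 0.340 M⁻¹ min⁻¹)
    nucleophile + acid set free ⇌ protonated nucleophile, settled at all times (K = 5.90 × 10⁵ M⁻¹)

Put the end values back into the law: zeta returns c = 0.00380 h⁻¹ and beta 0.00434 h⁻¹, both less than the 0.00463 h⁻¹ from the earlier runs. In zeta at 2.00 h, target is made 1.60 times faster than it is used up, each step taken net. The loss of electrophile + target to side product B by itself gives target in zeta a half-life of 3.0 h at that moment, with side product B at 7.72%, counted with both electrophile units it holds.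

The numbers in the tables come from a simulation for substances that don't exist; the scatter is artificial.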